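**Retrosynthetic overview**
1. The 1,2-dioxane (the only ring of the target) is closed last, by intramolecular hydroperoxide oxa-Michael addition (C3–O) onto the (E)-enoate of acyclic hydroperoxide 17.
2. 17 comes from cyclopropyl carbinol 16 by stereoinvertive perhydrolysis at the quaternary cyclopropane carbon: this forms the C6–O bond, sets C6 and releases the (8E)-alkene in one operation (new step).
3. 16 comes from cyclopropanecarbaldehyde 11 and an alkenylzinc made from 1-phenylbut-2-yne; 11 comes from allylic alcohol 7 by Charette cyclopropanation, DIBAL/Wittig homologation and oxidation.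
4. 7 comes from Negishi coupling of the Roche-ester zinc homoenolate (C4 stereocentre) with (Z)-3-iodo-2-methylbut-2-en-1-ol (from but-2-yn-1-ol).
5. Ring order: cyclopropane (temporary, step 4), opened in step 9, then the 1,2-dioxane (step 10).

Assumption: the Charette dioxaborolane shows its usual facial preference on the tetrasubstituted (Z)-allylic alcohol 7 (assigned by analogy with cinnamyl alcohol, so the (4S,5S)-reagent gives the (1S,2R)-cyclopropane); if it selects the other face, its enantiomer is used.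

**Route**

Step 1
Reactants: 1 methyl (R)-3-hydroxy-2-methylpropanoate
Product: 2 methyl (S)-3-iodo-2-methylpropanoate
Conditions: I2, PPh3, imidazole, CH2Cl2, 0 °C → rt
Reagents that add atoms: iodine, II
Why: Appel iodination of the primary alcohol leaves the α-stereocentre untouched (R→S is only a CIP priority change).

Step 2
Reactants: 3 but-2-yn-1-ol
Product: 5 (Z)-3-iodo-2-methylbut-2-en-1-ol, via alkenylmagnesium chelate 4 (not isolated)
Conditions: MeMgBr (3 equiv), CuI (10 mol%), THF, 0 °C → reflux; then I2, −78 → 0 °C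
Reagents that add atoms: methylmagnesium bromide, C[Mg]Br; iodine, II
Why: Copper-catalysed anti-carbomagnesiation of the propargylic alkoxide (Duboudin type) puts methyl on C2 and magnesium on C3 cis to CH2O in a five-membered chelate, and iodinolysis with retention fixes the tetrasubstituted (Z)-geometry.

Step 3
Reactants: 2 methyl (S)-3-iodo-2-methylpropanoate, 5 (Z)-3-iodo-2-methylbut-2-en-1-ol
Product: 7 methyl (2R,4Z)-6-hydroxy-2,4,5-trimethylhex-4-enoate, via alkylzinc iodide 6 (not isolated)
Conditions: Zn dust (TMSCl/1,2-dibromoethane-activated), DMF, rt; then 5, Pd(OAc)2 (3 mol%), SPhos (6 mol%), THF/DMF, 40 °C (1.8 equiv of 6)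
Reagents that add atoms: none
Why: sp3–sp2 Negishi coupling of the configurationally stable zinc homoenolate proceeds with retention of alkene geometry, and the organozinc tolerates the ester and, with a fast SPhos catalyst, the free hydroxyl.

Step 4
Reactants: 7 methyl (2R,4Z)-6-hydroxy-2,4,5-trimethylhex-4-enoate
Product: 8 methyl (2R)-3-[(1S,2R)-2-(hydroxymethyl)-1,2-dimethylcyclopropyl]-2-methylpropanoate
Conditions: (4S,5S)-2-butyl-N,N,N′,N′-tetramethyl-1,3,2-dioxaborolane-4,5-dicarboxamide (1.2 equiv), Zn(CH2I)2·DME (from Et2Zn and CH2I2, 2.5 equiv), CH2Cl2, −10 °C → rt; minor diastereomer removed by chromatography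
Reagents that add atoms: bis(iodomethyl)zinc, IC[Zn]CI (made in the flask from diethylzinc and diiodomethane, ICI)
Why: Charette asymmetric Simmons–Smith cyclopropanation, in which the allylic alkoxide bound to the chiral dioxaborolane delivers CH2 syn-stereospecifically to one face of the (Z)-alkene and so sets both quaternary ring carbons (1S,2R), ring C1 being the future C6.

Step 5
Reactants: 8 methyl (2R)-3-[(1S,2R)-2-(hydroxymethyl)-1,2-dimethylcyclopropyl]-2-methylpropanoate
Product: 10 methyl (2E,4R)-5-[(1S,2R)-2-(hydroxymethyl)-1,2-dimethylcyclopropyl]-4-methylpent-2-enoate, via hydroxy aldehyde 9 (not isolated)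
Conditions: DIBAL-H (2.2 equiv), CH2Cl2, −78 °C; then Ph3P=CHCO2Me (2.5 equiv), −78 °C → rt
Reagents that add atoms: methyl (triphenylphosphoranylidene)acetate, COC(=O)C=P(c1ccccc1)(c1ccccc1)c1ccccc1
Why: One-pot half-reduction and Wittig olefination, where the aluminium hemiacetal releases the α-methyl aldehyde only as the stabilised ylide traps it, giving the (E)-enoate without epimerising C4.

Step 6
Reactants: 10 methyl (2E,4R)-5-[(1S,2R)-2-(hydroxymethyl)-1,2-dimethylcyclopropyl]-4-methylpent-2-enoate
Product: 11 methyl (2E,4R)-5-[(1S,2R)-2-formyl-1,2-dimethylcyclopropyl]-4-methylpent-2-enoate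
Conditions: Dess–Martin periodinane, NaHCO3, CH2Cl2, 0 °C → rt
Reagents that add atoms: none
Why: Dess–Martin oxidation of the primary cyclopropylmethanol to an aldehyde whose α-carbon is quaternary and cannot epimerise, with the enoate inert.

Step 7
Reactants: 12 benzyl bromide
Product: 13 (but-2-yn-1-yl)benzene
Conditions: 1-propynylmagnesium bromide (1.2 equiv), CuBr·SMe2 (5 mol%), THF, 0 → 50 °C
Reagents that add atoms: 1-propynylmagnesium bromide, CC#C[Mg]Br
Why: Copper-catalysed sp–sp3 coupling of an alkynyl Grignard reagent with a benzylic bromide.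

Step 8
Reactants: 13 (but-2-yn-1-yl)benzene, 11 methyl (2E,4R)-5-[(1S,2R)-2-formyl-1,2-dimethylcyclopropyl]-4-methylpent-2-enoate
Product: 16 methyl (2E,4R)-5-{(1S,2R)-2-[(2E)-1-hydroxy-2-methyl-4-phenylbut-2-en-1-yl]-1,2-dimethylcyclopropyl}-4-methylpent-2-enoate (both carbinol epimers), via alkenylzirconocene chloride 14 (not isolated), via alkenyl(methyl)zinc 15 (not isolated)
Conditions: 13 (1.5 equiv), Cp2Zr(H)Cl (1.6 equiv), CH2Cl2, rt; Me2Zn (1.5 equiv), −65 °C; then 11, 0 °C → rt
Reagents that add atoms: none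
Why: Schwartz syn-hydrozirconation places Zr on the methyl-bearing alkyne carbon, fixing the (E)-C10=C11 geometry, and Zr→Zn transmetalation gives an alkenylzinc that adds to the aldehyde but not to the enoate; the carbinol configuration is irrelevant because that carbon is ionised next.

Step 9
Reactants: 16 methyl (2E,4R)-5-{(1S,2R)-2-[(2E)-1-hydroxy-2-methyl-4-phenylbut-2-en-1-yl]-1,2-dimethylcyclopropyl}-4-methylpent-2-enoate
Product: 17 methyl (2E,4R,6R,8E,10E)-6-hydroperoxy-4,6,8,10-tetramethyl-12-phenyldodeca-2,8,10-trienoate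
Conditions: anhydrous H2O2 in Et2O (10 equiv), Sc(OTf)3 (5 mol%), MgSO4, Et2O/CH2Cl2, −40 → −10 °C; Et3N quench, cold silica filtration
Reagents that add atoms: hydrogen peroxide, OO
Why: Proposed new method: Lewis-acid ionisation of the allyl- and cyclopropyl-stabilised carbinol gives a non-classical cyclopropylcarbinyl cation that H2O2 attacks at the quaternary ring carbon anti to the breaking ring bond, so the C6–O bond forms with inversion ((1S)-cyclopropane → (6R)-hydroperoxide) while the ring opens to the (8E)-alkene (the dienyl group sits exo, away from the cis CH2 arm, in the bisected cation) and reversibly formed allylic hydroperoxides funnel to the strain-released product; the closest known reaction type is the stereoinvertive homoallylic substitution of cyclopropylcarbinols at a quaternary ring carbon by halide, azide, water or alcohols (Julia–Johnson-type opening), not yet shown with a peroxide nucleophile.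

Step 10
Reactants: 17 methyl (2E,4R,6R,8E,10E)-6-hydroperoxy-4,6,8,10-tetramethyl-12-phenyldodeca-2,8,10-trienoate
Product: 18 methyl 2-[(3S,4R,6R)-4,6-dimethyl-6-[(2E,4E)-2,4-dimethyl-6-phenylhexa-2,4-dien-1-yl]-1,2-dioxan-3-yl]acetate
Conditions: Et2NH (0.5 equiv), CF3CH2OH, rt
Reagents that add atoms: none
Why: Amine-mediated 6-exo-trig hydroperoxide oxa-Michael addition through a chair transition state with the C6 dienylmethyl group, the C4 methyl and the enoate equatorial (C6 methyl axial) and C4–H eclipsing the enoate, which gives the 3,4-trans (3S) ring, also the thermodynamic all-equatorial isomer.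

**Compound list**
1 | methyl (R)-3-hydroxy-2-methylpropanoate | COC(=O)[C@H](C)CO | starting material
2 | methyl (S)-3-iodo-2-methylpropanoate | COC(=O)[C@H](C)CI | intermediate
3 | but-2-yn-1-ol | CC#CCO | starting material
4 | bromo[(Z)-4-(bromomagnesiooxy)-3-methylbut-2-en-2-yl]magnesium (alkenylmagnesium chelate) | Br[Mg]OC/C(C)=C(C)\[Mg]Br | intermediate
5 | (Z)-3-iodo-2-methylbut-2-en-1-ol | OC/C(C)=C(C)\I | intermediate
6 | [(S)-3-methoxy-2-methyl-3-oxopropyl]zinc iodide | COC(=O)[C@H](C)C[Zn]I | intermediate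
7 | methyl (2R,4Z)-6-hydroxy-2,4,5-trimethylhex-4-enoate | COC(=O)[C@H](C)C/C(C)=C(C)\CO | intermediate
8 | methyl (2R)-3-[(1S,2R)-2-(hydroxymethyl)-1,2-dimethylcyclopropyl]-2-methylpropanoate | OC[C@]1(C)C[C@]1(C)C[C@@H](C)C(=O)OC | intermediate
9 | (2R)-3-[(1S,2R)-2-(hydroxymethyl)-1,2-dimethylcyclopropyl]-2-methylpropanal | OC[C@]1(C)C[C@]1(C)C[C@@H](C)C=O | intermediate
10 | methyl (2E,4R)-5-[(1S,2R)-2-(hydroxymethyl)-1,2-dimethylcyclopropyl]-4-methylpent-2-enoate | OC[C@]1(C)C[C@]1(C)C[C@@H](C)/C=C/C(=O)OC | intermediate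
11 | methyl (2E,4R)-5-[(1S,2R)-2-formyl-1,2-dimethylcyclopropyl]-4-methylpent-2-enoate | O=C[C@]1(C)C[C@]1(C)C[C@@H](C)/C=C/C(=O)OC | intermediate
12 | benzyl bromide | BrCc1ccccc1 | starting material
13 | (but-2-yn-1-yl)benzene | CC#CCc1ccccc1 | intermediate
14 | chloro[(E)-4-phenylbut-2-en-2-yl]zirconocene | C/C(=C\Cc1ccccc1)[Zr](Cl)(C1C=CC=C1)C1C=CC=C1 | intermediate
15 | methyl[(E)-4-phenylbut-2-en-2-yl]zinc | C/C(=C\Cc1ccccc1)[Zn]C | intermediate
16 | methyl (2E,4R)-5-{(1S,2R)-2-[(2E)-1-hydroxy-2-methyl-4-phenylbut-2-en-1-yl]-1,2-dimethylcyclopropyl}-4-methylpent-2-enoate | OC(/C(C)=C/Cc1ccccc1)[C@]2(C)C[C@]2(C)C[C@@H](C)/C=C/C(=O)OC | intermediate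
17 | methyl (2E,4R,6R,8E,10E)-6-hydroperoxy-4,6,8,10-tetramethyl-12-phenyldodeca-2,8,10-trienoate | COC(=O)/C=C/[C@H](C)C[C@@](C)(OO)C/C(C)=C/C(C)=C/Cc1ccccc1 | intermediate
18 | methyl 2-[(3S,4R,6R)-4,6-dimethyl-6-[(2E,4E)-2,4-dimethyl-6-phenylhexa-2,4-dien-1-yl]-1,2-dioxan-3-yl]acetate | COC(=O)C[C@@H]1OO[C@@](C)(C/C(C)=C/C(C)=C/Cc2ccccc2)C[C@H]1C | target

**Totals**
Total step count: 10. Longest linear sequence: 8 steps (1, 3, 4, 5, 6, 8, 9, 10).

**Three steps most likely to fail**

Step 9 (the new step). Risks are capture of the cation at its allylic termini or by water, partial loss of stereospecificity, and acid-induced Hock cleavage of 17. The fallback uses known chemistry and sets out from 16. TMSBr in CH2Cl2 at −78 °C carries out the established stereoinvertive homoallylic bromination and gives the tertiary bromide methyl (2E,4R,6R,8E,10E)-6-bromo-4,6,8,10-tetramethyl-12-phenyldodeca-2,8,10-trienoate F1. Silver-assisted perhydrolysis of this tertiary bromide (AgOCOCF3, anhydrous H2O2, Et2O, 0 °C) then returns to the route at 17. This second substitution passes through an ion pair, so some C6 epimer is expected and is removed by chromatography after step 10.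

Step 8. Risks are incomplete regiocontrol in the hydrozirconation of an internal alkyne and slow addition to the hindered aldehyde next to a quaternary carbon. The fallback sets out from 11 and builds the same cation precursor from the other end. Wittig reaction with 2-(triphenylphosphoranylidene)propanal (toluene, 90 °C) gives the enal methyl (2E,4R)-5-{(1S,2S)-1,2-dimethyl-2-[(1E)-2-methyl-3-oxoprop-1-en-1-yl]cyclopropyl}-4-methylpent-2-enoate F2. Benzylmagnesium chloride (1.05 equiv, THF, −78 °C) adds to the aldehyde much faster than to the enoate and gives the transposed allylic alcohol methyl (2E,4R)-5-{(1S,2S)-2-[(1E)-3-hydroxy-2-methyl-4-phenylbut-1-en-1-yl]-1,2-dimethylcyclopropyl}-4-methylpent-2-enoate F3. Under the step 9 conditions F3 ionises to the same allyl/cyclopropylcarbinyl cation as 16, so the fallback comes back at 17; any (10Z) isomer is separated there.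

Step 10. The risk is modest 3,4-trans selectivity, because allylic strain is weak in an (E)-enoate. The fallback sets out from 8 and changes the alkene geometry so that allylic strain locks the transition state. DIBAL-H reduction to 9 followed by Still–Gennari olefination ((CF3CH2O)2P(O)CH2CO2Me, KHMDS, 18-crown-6, THF, −78 °C) gives methyl (2Z,4R)-5-[(1S,2R)-2-(hydroxymethyl)-1,2-dimethylcyclopropyl]-4-methylpent-2-enoate F4. Dess–Martin oxidation gives methyl (2Z,4R)-5-[(1S,2R)-2-formyl-1,2-dimethylcyclopropyl]-4-methylpent-2-enoate F5. Addition of 15 as in step 8 gives methyl (2Z,4R)-5-{(1S,2R)-2-[(2E)-1-hydroxy-2-methyl-4-phenylbut-2-en-1-yl]-1,2-dimethylcyclopropyl}-4-methylpent-2-enoate F6. Perhydrolysis as in step 9 gives methyl (2Z,4R,6R,8E,10E)-6-hydroperoxy-4,6,8,10-tetramethyl-12-phenyldodeca-2,8,10-trienoate F7. With Et2NH in CF3CH2OH, F7 must cyclise through the H-eclipsed conformer, and the route is rejoined at 18.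

**Further compounds**
F1 | step 9 | methyl (2E,4R,6R,8E,10E)-6-bromo-4,6,8,10-tetramethyl-12-phenyldodeca-2,8,10-trienoate | COC(=O)/C=C/[C@H](C)C[C@@](C)(Br)C/C(C)=C/C(C)=C/Cc1ccccc1
F2 | step 8 | methyl (2E,4R)-5-{(1S,2S)-1,2-dimethyl-2-[(1E)-2-methyl-3-oxoprop-1-en-1-yl]cyclopropyl}-4-methylpent-2-enoate | O=C/C(C)=C/[C@]1(C)C[C@]1(C)C[C@@H](C)/C=C/C(=O)OC
F3 | step 8 | methyl (2E,4R)-5-{(1S,2S)-2-[(1E)-3-hydroxy-2-methyl-4-phenylbut-1-en-1-yl]-1,2-dimethylcyclopropyl}-4-methylpent-2-enoate | OC(Cc1ccccc1)/C(C)=C/[C@]2(C)C[C@]2(C)C[C@@H](C)/C=C/C(=O)OC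
F4 | step 10 | methyl (2Z,4R)-5-[(1S,2R)-2-(hydroxymethyl)-1,2-dimethylcyclopropyl]-4-methylpent-2-enoate | OC[C@]1(C)C[C@]1(C)C[C@@H](C)/C=C\C(=O)OC
F5 | step 10 | methyl (2Z,4R)-5-[(1S,2R)-2-formyl-1,2-dimethylcyclopropyl]-4-methylpent-2-enoate | O=C[C@]1(C)C[C@]1(C)C[C@@H](C)/C=C\C(=O)OC
F6 | step 10 | methyl (2Z,4R)-5-{(1S,2R)-2-[(2E)-1-hydroxy-2-methyl-4-phenylbut-2-en-1-yl]-1,2-dimethylcyclopropyl}-4-methylpent-2-enoate | OC(/C(C)=C/Cc1ccccc1)[C@]2(C)C[C@]2(C)C[C@@H](C)/C=C\C(=O)OC
F7 | step 10 | methyl (2Z,4R,6R,8E,10E)-6-hydroperoxy-4,6,8,10-tetramethyl-12-phenyldodeca-2,8,10-trienoate | COC(=O)/C=C\[C@H](C)C[C@@](C)(OO)C/C(C)=C/C(C)=C/Cc1ccccc1
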